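Numbering: C1 (C=O), C2 and C3 (CHMe), C4 (CHAr); ring A = C4a–C8a (6-OMe, 7-OH); ring B = the carbocycle C1–C4/C4a/C8a; primed atoms = veratryl ring.
Cuts: C4–C4a (ring B), then C1–C8a, then C4–C1′. The remainder, C1–C2(Me)–C3(Me)–C4 with cis methyls, is meso-2,3-dimethylsuccinic anhydride.
Forward: the veratryl ring goes onto C4 by a desymmetrising acylation, the ketone becomes a lactone, ring A goes onto C1 as an aryllithium, and ring B is closed last.
Difficulty: C4 bears two aryl groups that differ only in OH versus OMe, so no open-chain method can tell its faces apart. C2 is enolisable, so only C3 is robust.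
Stereochemistry: a chiral Rh catalyst picks one enantiotopic carbonyl of the meso anhydride (C2 and C3 absolute). C3 then relays to C4 in the ring closure and to C2 in a final kinetic ketonisation.
Enabling feature: 4′-OMe is para to C4 (planar cation), O7 is para to C4a (the attacking carbon, despite the ortho C1 acyl group), and C1=O blocks ionisation at the second benzylic site. All C4 epimers and ring–chain tautomers of the open precursor therefore funnel into one 3,4-trans tetralone.

Key step: step 6

Assumption: the sense of induction of the TADDOL phosphoramidite is treated as adjustable; the antipode is used that directs Rh into the carbonyl bonded to the (R)-configured carbon of 2, and both antipodes are accessible from the two tartaric acids.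

Step 1
Reactants: 1 meso-2,3-dimethylsuccinic acid
Product: 2 cis-2,3-dimethylsuccinic anhydride [(3R,4S)-3,4-dimethyldihydrofuran-2,5-dione; meso]
Conditions: AcCl (neat), reflux; evaporation
Reagents that add atoms: none
Why: Cyclodehydration of the 1,4-diacid through its mixed anhydride closes the five-membered anhydride under mild acidic conditions that leave both α-stereocentres untouched, so the meso (cis) relation is carried over.

Step 2
Reactants: 2 cis-2,3-dimethylsuccinic anhydride; 3 4-bromo-1,2-dimethoxybenzene
Product: 6 (2S,3R)-4-(3,4-dimethoxyphenyl)-2,3-dimethyl-4-oxobutanoic acid, via 3,4-dimethoxyphenyllithium 4 (not isolated), via 3,4-dimethoxyphenylzinc triflate 5 (not isolated)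
Conditions: 3, n-BuLi, THF, −78 °C; Zn(OTf)2, −78 °C → rt; then 2, [Rh(cod)Cl]2 (4 mol %), TADDOL-derived P–NMe2 phosphoramidite (8 mol %), THF, 50 °C; 1 M HCl
Reagents that add atoms: n-butyllithium, CCCC[Li]; zinc triflate, [Zn+2].[O-]S(=O)(=O)C(F)(F)F.[O-]S(=O)(=O)C(F)(F)F (they supply Li of 4 and Zn/OTf of 5; no atom of either remains in 6)
Why: In this Rh(I)/phosphoramidite-catalysed enantioselective desymmetrising acylation (anhydride cross-coupling) the chiral Rh complex inserts into one of the two enantiotopic acyl–O bonds of meso-2, transmetalation from 5 and reductive elimination forge C4–C1′, the cis relation of C2/C3 comes from 2 and their absolute sense from the ligand, and the neutral zinc carboxylate medium neither adds to the new ketone nor enolises C3, a reaction type established on this very anhydride with alkoxy-substituted arylzincs made in situ.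

Step 3
Reactants: 6 (2S,3R)-4-(3,4-dimethoxyphenyl)-2,3-dimethyl-4-oxobutanoic acid
Product: 8 (3S,4R,5RS)-5-(3,4-dimethoxyphenyl)-3,4-dimethyldihydrofuran-2(3H)-one (both C5 epimers), via hydroxy acid 7 (not isolated)
Conditions: NaBH4, MeOH, 0 °C; then 2 M HCl, rt
Reagents that add atoms: none
Why: Borohydride reduction of the aryl ketone followed by acid-promoted γ-lactonisation removes the only enolisable position next to C3, the new carbinol centre (C4 of the target) needs no control because it is planarised in step 6, and any material epimerised at C3 is diastereomeric (C2 still intact) and can be detected and removed here.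

Step 4
Reactants: 9 5-bromo-2-methoxyphenol
Product: 10 2-(5-bromo-2-methoxyphenoxy)tetrahydro-2H-pyran
Conditions: 3,4-dihydro-2H-pyran, PPTS (cat.), CH2Cl2, rt
Reagents that add atoms: 3,4-dihydro-2H-pyran, C1=COCCC1
Why: Acid-catalysed acetalisation (THP ether formation) masks the acidic phenol for the halogen–lithium exchange with a group that falls off by itself under the acid of step 6.

Step 5
Reactants: 10 2-(5-bromo-2-methoxyphenoxy)tetrahydro-2H-pyran; 8 lactone (both C5 epimers)
Product: 12 (2S,3R,4RS)-4-(3,4-dimethoxyphenyl)-4-hydroxy-1-[4-methoxy-3-(tetrahydro-2H-pyran-2-yloxy)phenyl]-2,3-dimethylbutan-1-one (in ring–chain equilibrium with its cyclic hemiketal), via aryllithium 11 (not isolated)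
Conditions: 10, n-BuLi, THF, −78 °C; then 8, −78 °C; AcOH, −78 °C
Reagents that add atoms: n-butyllithium, CCCC[Li] (supplies Li of 11; no atom remains in 12)
Why: Halogen–lithium exchange followed by mono-addition of the aryllithium to the γ-lactone, whose tetrahedral lithium hemiketal alkoxide persists at −78 °C and so prevents a second addition, forms C1–C8a para to the methoxy group as fixed by the bromine position, creates no stereocentre, and is a standard acylation of 3,4-dimethyl-5-arylbutyrolactones in lignan chemistry.

Step 6
Reactants: 12 hydroxy ketone (C4 and acetal epimers, ring–chain tautomers)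
Product: 14 (3S,4R)-4-(3,4-dimethoxyphenyl)-7-hydroxy-6-methoxy-2,3-dimethyl-3,4-dihydronaphthalen-1(2H)-one (C2 epimers), via C4 benzylic cation 13 (not isolated)
Conditions: TfOH (10 mol %), HFIP (0.01 M), argon, 0 °C → rt
Reagents that add atoms: none
Why: TfOH in weakly basic, strongly ionising HFIP cleaves the THP acetal and ionises C4–OH of 12 (from the open form or through its cyclic hemiketal) to the planar secondary benzylic cation 13, which is stabilised by the 4′-OMe group para to C4; C4a of ring A attacks it, and loss of the C4a proton rearomatises ring A and returns the acid. The closest known reaction types are the intramolecular dehydrative Friedel–Crafts alkylation that closes aryltetralin lignans and the Lewis-acid cyclisation of 2-arylcyclopropyl aryl ketones to 4-aryl-1-tetralones, which runs through the same cation and the same aroyl-ring nucleophile. Ring B closes as a six-membered ring by electrophilic aromatic substitution, endo with respect to the C4a=C8a bond of ring A, through a chair-like transition state. The new stereocentre C4 is controlled by C3: A(1,3) strain in 13 puts C3–H in the cation plane beside the veratryl ortho-hydrogen, so that C3–Me and the C2 tether lie on opposite faces, and since ring A can only arrive from the tether face the veratryl group should end up trans to C3–Me, whichever C4 epimer or tautomer of 12 was ionised. The step needs site selectivity for C4a over C8 and for C4 over C1, and the substrate secures both, because O7 is para to C4a whereas C8 is wedged between O7 and the acyl carbon, and because C1 is a carbonyl carbon that cannot ionise; high dilution holds back intermolecular alkylation. Reversible capture of 13 by the ketone oxygen and enolisation can scramble C2 but not C3, so 14 is taken on as a C2 mixture that step 7 converges.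

Step 7
Reactants: 14 tetralone (C2 epimers)
Product: 16 schisandrone [(2S,3S,4R)-4-(3,4-dimethoxyphenyl)-7-hydroxy-6-methoxy-2,3-dimethyl-3,4-dihydronaphthalen-1(2H)-one], via dilithium phenolate enolate 15 (not isolated)
Conditions: LDA (2.3 equiv), THF, −78 °C; cannulation into AcOH/THF, −78 °C
Reagents that add atoms: lithium diisopropylamide, CC(C)N([Li])C(C)C (supplies Li of 15; no atom remains in 16)
Why: Deprotonation erases C2 in both epimers to the single enolate 15, in which peri strain (C4-aryl against H5) and A(1,2) strain (C2–Me against C3–Me) hold the C4-aryl and C3–Me groups trans-diaxial, so that kinetic ketonisation (stereoelectronically axial C-protonation on the face anti to the neighbouring pseudoaxial C3–Me) should put H2 on the aryl face and C2–Me cis to C3–Me, and the cold buffered quench leaves no base to re-equilibrate the product.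

Compound list
1 | meso-2,3-dimethylsuccinic acid | OC(=O)[C@@H](C)[C@@H](C)C(=O)O | starting material
2 | cis-2,3-dimethylsuccinic anhydride (meso) | O=C1[C@@H](C)[C@@H](C)C(=O)O1 | intermediate
3 | 4-bromo-1,2-dimethoxybenzene | COc1ccc(Br)cc1OC | starting material
4 | 3,4-dimethoxyphenyllithium | COc1ccc([Li])cc1OC | intermediate
5 | 3,4-dimethoxyphenylzinc triflate | COc1ccc([Zn]OS(=O)(=O)C(F)(F)F)cc1OC | intermediate
6 | (2S,3R)-4-(3,4-dimethoxyphenyl)-2,3-dimethyl-4-oxobutanoic acid | OC(=O)[C@@H](C)[C@@H](C)C(=O)c1ccc(OC)c(OC)c1 | intermediate
7 | (2S,3R,4RS)-4-(3,4-dimethoxyphenyl)-4-hydroxy-2,3-dimethylbutanoic acid | OC(=O)[C@@H](C)[C@@H](C)C(O)c1ccc(OC)c(OC)c1 | intermediate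
8 | (3S,4R,5RS)-5-(3,4-dimethoxyphenyl)-3,4-dimethyldihydrofuran-2(3H)-one | O=C1[C@@H](C)[C@@H](C)C(c2ccc(OC)c(OC)c2)O1 | intermediate
9 | 5-bromo-2-methoxyphenol | COc1ccc(Br)cc1O | starting material
10 | 2-(5-bromo-2-methoxyphenoxy)tetrahydro-2H-pyran | COc1ccc(Br)cc1OC1CCCCO1 | intermediate
11 | [4-methoxy-3-(tetrahydro-2H-pyran-2-yloxy)phenyl]lithium | COc1ccc([Li])cc1OC1CCCCO1 | intermediate
12 | (2S,3R,4RS)-4-(3,4-dimethoxyphenyl)-4-hydroxy-1-[4-methoxy-3-(tetrahydro-2H-pyran-2-yloxy)phenyl]-2,3-dimethylbutan-1-one | COc1ccc(cc1OC1CCCCO1)C(=O)[C@@H](C)[C@@H](C)C(O)c1ccc(OC)c(OC)c1 | intermediate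
13 | C4 benzylic cation (free phenol, C3 as in 12, C2 labile) | COc1ccc(cc1O)C(=O)C(C)[C@@H](C)[CH+]c1ccc(OC)c(OC)c1 | intermediate
14 | (3S,4R)-4-(3,4-dimethoxyphenyl)-7-hydroxy-6-methoxy-2,3-dimethyl-3,4-dihydronaphthalen-1(2H)-one, C2 epimers | COc1cc2c(cc1O)C(=O)C(C)[C@@H](C)[C@@H]2c1ccc(OC)c(OC)c1 | intermediate
15 | dilithium 7-phenolate/C1–C2 enolate of 14 | COc1cc2c(cc1O[Li])C(O[Li])=C(C)[C@@H](C)[C@@H]2c1ccc(OC)c(OC)c1 | intermediate
16 | schisandrone, (2S,3S,4R) | COc1cc2c(cc1O)C(=O)[C@@H](C)[C@@H](C)[C@@H]2c1ccc(OC)c(OC)c1 | target

Total step count: 7. Longest linear sequence: 6 (steps 1, 2, 3, 5, 6, 7); step 4 is the side branch.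

Steps most likely to fail

Step 6. Three processes could defeat the closure:
- The cation may be held back as its adduct with the ketone oxygen and drained by dehydrogenation to an aromatic heterocycle.
- Proton loss from C3 may erode the only fixed stereocentre.
- Attack by the acyl-bearing ring may be too slow to compete with intermolecular alkylation by the cation or by the released acetal fragment.

The fallback sets out from 12 and comes back at 14. MsCl/Et3N (CH2Cl2, −20 °C) converts 12 into the benzylic chloride F1. KOtBu (THF, −78 → 0 °C) closes the ketone enolate onto C4 (3-exo-tet) to the donor–acceptor cyclopropyl ketone F2, in which C3 is untouched. SnCl4 in MeNO2 (0 °C) then opens F2 to a tin enolate/benzylic cation pair, whose ring A is that of an enolate and no longer that of a ketone. This Lewis-acid cyclisation of 2-arylcyclopropyl aryl ketones to 4-aryl-1-tetralones is known chemistry, cleaves the THP acetal on the way, and rejoins the route at 14.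

Step 7. Facial selectivity of C-protonation may be poor. Alternatively, O-protonation may be followed by slow, less selective ketonisation during work-up. The fallback sets out from 14 and comes back at 16. TMSOTf/Et3N (CH2Cl2, 0 °C) converts 14 into the bis(trimethylsilyl) enol ether F3. F3 is protonated in toluene at −78 °C with the matched enantiomer of the BINOL·SnCl4 Lewis-acid-assisted Brønsted acid, so the face is chosen by the reagent as well as by the substrate. Mild aqueous acid removes the aryl silyl ether and gives 16.

Step 2. Discrimination of the enantiotopic carbonyl groups may be insufficient, transmetalation of the electron-rich arylzinc may be sluggish, or C3 may epimerise at 50 °C. The fallback sets out from 2 and comes back at 8: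
- Cinchona-alkaloid-catalysed methanolysis [(DHQD)2AQN or its pseudo-enantiomer, MeOH, Et2O, −20 °C] opens 2 to the hemiester F4.
- The free acid end of F4 acylates 1,2-dimethoxybenzene para to a methoxy group (TFAA, cat. H3PO4, mixed-anhydride Friedel–Crafts acylation) to give the keto ester F5.
- NaBH4 (MeOH, 0 °C) reduces F5 to the hydroxy ester F6.
- Acid lactonises F6 with loss of methanol to 8.

Further compounds
F1 | step 6 | (2S,3R,4RS)-4-chloro-4-(3,4-dimethoxyphenyl)-1-[4-methoxy-3-(tetrahydro-2H-pyran-2-yloxy)phenyl]-2,3-dimethylbutan-1-one | COc1ccc(cc1OC1CCCCO1)C(=O)[C@@H](C)[C@@H](C)C(Cl)c1ccc(OC)c(OC)c1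
F2 | step 6 | [3-(3,4-dimethoxyphenyl)-1,2-dimethylcyclopropyl][4-methoxy-3-(tetrahydro-2H-pyran-2-yloxy)phenyl]methanone, CHMe carbon configured as C3 of 12, other ring carbons as formed | COc1ccc(cc1OC1CCCCO1)C(=O)C1(C)[C@@H](C)C1c1ccc(OC)c(OC)c1
F3 | step 7 | (3S,4R)-configured 1,7-bis(trimethylsilyloxy)-4-(3,4-dimethoxyphenyl)-6-methoxy-2,3-dimethyl-3,4-dihydronaphthalene | COc1cc2c(cc1O[Si](C)(C)C)C(O[Si](C)(C)C)=C(C)[C@@H](C)[C@@H]2c1ccc(OC)c(OC)c1
F4 | step 2 | (2R,3S)-4-methoxy-2,3-dimethyl-4-oxobutanoic acid | COC(=O)[C@@H](C)[C@@H](C)C(=O)O
F5 | step 2 | methyl (2S,3R)-4-(3,4-dimethoxyphenyl)-2,3-dimethyl-4-oxobutanoate | COC(=O)[C@@H](C)[C@@H](C)C(=O)c1ccc(OC)c(OC)c1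
F6 | step 2 | methyl (2S,3R,4RS)-4-(3,4-dimethoxyphenyl)-4-hydroxy-2,3-dimethylbutanoate | COC(=O)[C@@H](C)[C@@H](C)C(O)c1ccc(OC)c(OC)c1
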